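Slowness is what I look for first: which clock in these flasks is still running at the asked time?

| setting | teal | blue | flask |
|---|---|---|---|
| substrate | 0.25 M (in portions, 3) | 0.25 M (in portions, 3) | 0.25 M (in portions, 3) |
| partner | 0.19 M | 0.75 M | 0.375 M |
| precatalyst | 0.50 mM | 0.50 mM | 0.50 mM |
| remark | run made earlier; portions every 25 s | run made earlier; portions every 25 s | the portions of substrate follow each other after 25 s, the first at the start |
| time |  |  | 40 min |

- teal (time / min: substrate / %, target / %, isomer of the product A / %): 6.00: 51, 23, 15; 12.0: 46, 27, 21; 20.0: 48, 24, 20; 25.0: 44, 24, 20; 30.0: 48, 27, 22; 40.0: 45, 23, 18
- blue (time / min: substrate / %, target / %, isomer of the product A / %): 6.00: 11, 44, 27; 12.0: 8, 44, 35; 20.0: 9, 39, 32; 25.0: 8, 43, 35; 30.0: 9, 39, 37; 40.0: 9, 44, 35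

(standard deviation of a reading: 2 percentage points)

- the reaction counts as stopped when no species that holds the substrate changes by six tenths of a point or more over the second half of the time

1. which holds at 40 min: what has brought the reaction to rest, or that it has not come to rest (all of the substrate has reacted / no working catalyst is left / it is still moving / the partner has run out first / forward and back rates have come level)
2. share of the substrate used up at 40 min
3. target at 40 min, in percent of the substrate charged
4. isomer of the product A at 40 min, in percent of the substrate charged
5. isomer of the product B at 40 min, in percent of the substrate charged

The quickest clock is the feed, over after 0.833 min, well before the first reading at 6.00 min, so I treat the substrate as charged at once. Next comes the fall of the substrate: at that first reading the blue run already holds 11%. Then the split among products follows: in the blue run, isomer of the product A over target reads 0.614 at first and 0.833 on average later. From 12.0 min on, both runs wander within about their scatter of 2 percentage points, and that is earlier than the asked time, so I ask where the reaction stops.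

The later readings average 46.2% substrate in the teal run and 8.60% in the blue run. Taking one partner per substrate, the teal run keeps 0.0555 M of partner, so it has not stopped for lack of partner. Dividing the share used by the share left and by the partner left gives 21.0 M⁻¹ for the teal run and 20.4 M⁻¹ for the blue run, nearly equal although their partner charges differ by a factor of 3.95. Their mean, 20.7 M⁻¹, is the rest quotient I carry, the share used over the share left times the partner left; the usual term is an equilibrium constant, here for all products together.

Setting the flask's net rate to zero at this quotient gives a quadratic, whose smaller root is 78.7% used. The readings give target 46.0% and isomer of the product A 37.9% of what is used, and I give the remainder to isomer of the product B. So I expect forward and back rates to have come level by 40 min, with target 36.2%, isomer of the product A 29.8% and isomer of the product B 12.7%.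

The forecast says forward and back rates have come level, with 78% used, target 36%, isomer of the product A 30% and isomer of the product B 12%, on the ground “These agree, so forward and back rates have come level”. My conversion stands 0.70 points above the forecast's, and my isomer of the product B stands 0.68 points above its figure.

The result at 40 min for the flask is this: forward and back rates have come level, with 79.0% used, target 35.7%, isomer of the product A 29.8% and isomer of the product B 13.6%.

    substrate + partner ⇌ target (K = 9.60 M⁻¹, k = 0.0180 M⁻¹ s⁻¹)
    substrate + partner ⇌ isomer of the product A (K = 8.00 M⁻¹, k = 0.00680 M⁻¹ s⁻¹)
    target + catalyst ⇌ isomer of the product A + catalyst, rate k3*[catalyst]*[target] forward; the back reaction follows from the equilibrium constant (k = 13.0 M⁻¹ s⁻¹)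
    precatalyst → catalyst (k = 7.40 × 10⁻⁴ s⁻¹)
    target ⇌ isomer of the product B (K = 0.380, k = 0.00310 s⁻¹)

The flask's rest quotient is 21.2 M⁻¹. For the neighbour flask with 0.094 M of partner, the carried 20.7 M⁻¹ gives 29.5% used, and that flask gives 29.7%. In the flask itself the substrate stands at 21.0% at 20.0 min and 21.0% at 40.0 min, while catalyst stands at 83.1% of its charge. At 400 min catalyst reaches 100%, yet conversion is 79.0%, with target 35.7%, isomer of the product A 29.8% and isomer of the product B 13.6%.

All runs stem from a simulated flask for an exercise; the scatter is artificial.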